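## Retrosynthetic overview

1. Target 20 ⇐ ester 18 by desilylation and saponification; 18 ⇐ alkene 16 + methyl acrylate by an ene reaction (C4–C bond, C4 stereocentre and the C3 isopropylidene in one step).
2. 16 ⇐ enol triflate 15 ⇐ octalone 13 by conjugate methylation (C5 quaternary centre, cis ring fusion) with O-triflation of the enolate.
3. 13 ⇐ aldehyde 5 + aryl Grignard 9, then ketal hydrolysis, enone conjugation and benzylic deoxygenation.
4. 5 ⇐ diene 3 + tiglic aldehyde 4 by a catalytic asymmetric Diels–Alder reaction (sets C8, C9 and C10).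
5. Ring order: ring A carbons arrive as the cyclohexene of 3; ring B is formed by the [4+2] step; ring A is functionalised last.

Convention: decalin numbering throughout (ring A = C10, C1, C2, C3, C4, C5; ring B = C5 to C10); α is the face of the C10 hydrogen, β the other face; Ar = 5-methoxy-3-methyl-2-[tri(propan-2-yl)silyloxy]phenyl. In this numbering the target is (4S,5R,8R,9S,10S): 4α chain, 5α-Me, 8α-Me, 9α-Me, 9β-CH2Ar, 10α-H.

Assumption: the (S)-oxazaborolidinium catalyst is taken to give the (8R,9S,10R) adduct 5; if the facial sense is the opposite, the (R)-catalyst is used and nothing else changes.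

## Route

Step 1
Reactants: 1 2-(1,4-dioxaspiro[4.5]dec-7-en-8-yl)-4,4,5,5-tetramethyl-1,3,2-dioxaborolane; 2 bromoethene
Product: 3 8-ethenyl-1,4-dioxaspiro[4.5]dec-7-ene
Conditions: Pd(dppf)Cl2 (3 mol %), K3PO4, THF/H2O, 50 °C, sealed tube
Reagents that add atoms: none
Why: Suzuki–Miyaura coupling of an alkenyl boronate with vinyl bromide gives the achiral semicyclic 1,3-diene; no stereocentre is formed.

Step 2
Reactants: 3 8-ethenyl-1,4-dioxaspiro[4.5]dec-7-ene; 4 (E)-2-methylbut-2-enal
Product: 5 Diels–Alder aldehyde (C3 ethylene ketal; C5=C6 alkene; 9β-CHO; 9α-Me; 8α-Me; 10α-H)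
Conditions: (S)-o-tolyl-CBS oxazaborolidine (20 mol %), Tf2NH (18 mol %), CH2Cl2, −78 → −40 °C
Reagents that add atoms: none
Why: Oxazaborolidinium-catalysed (metal-free cationic Lewis acid) asymmetric Diels–Alder reaction of an α-substituted enal; the vinyl CH2 terminus bonds to the β-carbon ("ortho" adduct), the endo-CHO transition state puts CHO cis to C1 and the E-enal keeps the two methyls cis, so C8, C9 and C10 are set together and the catalyst fixes the absolute sense.

Step 3
Reactants: 6 4-methoxy-2-methylphenol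
Product: 7 2-bromo-4-methoxy-6-methylphenol
Conditions: NBS, CH2Cl2, 0 °C
Reagents that add atoms: N-bromosuccinimide, O=C1CCC(=O)N1Br
Why: Electrophilic aromatic bromination at the only free position ortho to the hydroxyl group, which outranks the methoxy group as director.

Step 4
Reactants: 7 2-bromo-4-methoxy-6-methylphenol
Product: 8 (2-bromo-4-methoxy-6-methylphenoxy)tri(propan-2-yl)silane
Conditions: TIPSOTf, 2,6-lutidine, CH2Cl2, 0 °C → rt
Reagents that add atoms: triisopropylsilyl trifluoromethanesulfonate, CC(C)[Si](OS(=O)(=O)C(F)(F)F)(C(C)C)C(C)C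
Why: O-silylation of the hindered phenol gives an ether that survives Grignard, acid, cuprate and Lewis acid steps and is removed by fluoride at the end.

Step 5
Reactants: 8 (2-bromo-4-methoxy-6-methylphenoxy)tri(propan-2-yl)silane; 5 Diels–Alder aldehyde
Product: 10 benzylic carbinol (5 with CHO converted to CH(OH)Ar; both carbinol epimers), via aryl Grignard reagent 9 (not isolated)
Conditions: Mg, LiCl, THF, 40 °C; then 5, −20 °C → rt; aq NH4Cl
Reagents that add atoms: none
Why: Grignard 1,2-addition to the neopentyl aldehyde joins the arene to C9; the new carbinol centre is formed as a mixture and is erased in step 6.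

Step 6
Reactants: 10 benzylic carbinol
Product: 13 arylmethyl octalone (C3 ketone; C4=C5 alkene; 9β-CH2Ar), via β,γ-unsaturated hydroxy ketone 11 (not isolated), via conjugated hydroxy enone 12 (not isolated)
Conditions: 2 M HCl, THF, 45 °C; crude; then Et3SiH, TFA, CH2Cl2, 0 °C
Reagents that add atoms: water, O
Why: Ketal hydrolysis and acid-mediated conjugation of the C5=C6 alkene into the enone, then ionic (silane) deoxygenation of the electron-rich benzylic alcohol, which cannot eliminate because C9 is quaternary; C8, C9 and C10 are untouched.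

Step 7
Reactants: 13 arylmethyl octalone
Product: 15 enol triflate (C3–OTf; C3=C4 alkene; 5α-Me; cis-fused), via lithium enolate 14 (not isolated)
Conditions: Me2CuLi (MeLi, CuI), Et2O, −30 → 0 °C; then PhNTf2, THF/DMPU, 0 °C → rt
Reagents that add atoms: lithium dimethylcuprate, [Li+].C[Cu-]C; N-phenylbis(trifluoromethanesulfonimide), O=S(=O)(N(c1ccccc1)S(=O)(=O)C(F)(F)F)C(F)(F)F
Why: Cuprate conjugate addition to the octalone delivers methyl axially on ring A to give the cis-fused decalin (5-Me cis to 10-H), and the regiodefined enolate is trapped on oxygen as the triflate.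

Step 8
Reactants: 15 enol triflate
Product: 16 isopropyl alkene (C3–CH(CH3)2; C3=C4 alkene)
Conditions: i-PrMgCl, Fe(acac)3 (5 mol %), THF/NMP, −30 °C
Reagents that add atoms: isopropylmagnesium chloride, CC(C)[Mg]Cl
Why: Iron-catalysed Kumada-type cross-coupling of an alkenyl triflate with a secondary alkyl Grignard reagent; no stereocentre is affected.

Step 9
Reactants: 16 isopropyl alkene; 17 methyl prop-2-enoate
Product: 18 methyl ester of the silyl-protected target (4α-CH2CH2CO2Me; C3 isopropylidene)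
Conditions: EtAlCl2 (2.2 equiv), 17 (5 equiv), CH2Cl2, 0 → 25 °C
Reagents that add atoms: none
Why: Proposed new method: an EtAlCl2-promoted intermolecular acrylate ene reaction on a ring-fused, neopentyl 1-isopropylcyclohexene. The Lewis-acid-bound acrylate attacks the less substituted alkene carbon C4 on the convex α face (anti to ring B) in an asynchronous six-membered transition state, and the tertiary isopropyl hydrogen, which is cis to the vinylic H-4 and lies under the enophile, is transferred to the acrylate α-carbon. This forms the C4–C bond, the C4 stereocentre and the tetrasubstituted C3 isopropylidene at once, while the alkylaluminium chloride scavenges protons that could isomerise the alkene. The closest known reaction type is the alkylaluminium chloride-promoted ene reaction of acrylates and propiolates with simple 1,1-disubstituted and trisubstituted alkenes, where a primary or secondary allylic hydrogen is transferred.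

Step 10
Reactants: 18 methyl ester of the silyl-protected target
Product: 20 3-[(1S,4aS,5S,6R,8aR)-5-[(2-hydroxy-5-methoxy-3-methylphenyl)methyl]-5,6,8a-trimethyl-2-(propan-2-ylidene)decahydronaphthalen-1-yl]propanoic acid, via phenol methyl ester 19 (not isolated)
Conditions: TBAF, THF, 0 °C → rt; then LiOH, MeOH/H2O, 45 °C; 1 M HCl work-up
Reagents that add atoms: lithium hydroxide, [Li+].[OH-]
Why: Fluoride desilylation of the aryl silyl ether followed by saponification in the same pot; no stereocentre or alkene is touched.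

## Compound list

1 | 2-(1,4-dioxaspiro[4.5]dec-7-en-8-yl)-4,4,5,5-tetramethyl-1,3,2-dioxaborolane | CC1(C)OB(OC1(C)C)C1=CCC2(CC1)OCCO2 | starting material
2 | bromoethene (vinyl bromide) | C=CBr | starting material
3 | 8-ethenyl-1,4-dioxaspiro[4.5]dec-7-ene | C=CC1=CCC2(CC1)OCCO2 | intermediate
4 | (E)-2-methylbut-2-enal (tiglic aldehyde) | C/C=C(\C)C=O | starting material
5 | Diels–Alder aldehyde, (8R,9S,10R): C3 ethylene ketal, C5=C6 alkene, 9β-CHO, 9α-Me, 8α-Me, 10α-H | O=C[C@]1(C)[C@@H]2CCC3(OCCO3)CC2=CC[C@H]1C | intermediate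
6 | 4-methoxy-2-methylphenol | COc1ccc(O)c(C)c1 | starting material
7 | 2-bromo-4-methoxy-6-methylphenol | COc1cc(C)c(O)c(Br)c1 | intermediate
8 | (2-bromo-4-methoxy-6-methylphenoxy)tri(propan-2-yl)silane | COc1cc(C)c(O[Si](C(C)C)(C(C)C)C(C)C)c(Br)c1 | intermediate
9 | {5-methoxy-3-methyl-2-[tri(propan-2-yl)silyloxy]phenyl}magnesium bromide | COc1cc(C)c(O[Si](C(C)C)(C(C)C)C(C)C)c([Mg]Br)c1 | intermediate (not isolated)
10 | benzylic carbinol: 5 with CHO converted to CH(OH)Ar, both carbinol epimers | COc1cc(C)c(O[Si](C(C)C)(C(C)C)C(C)C)c(C(O)[C@]2(C)[C@@H]3CCC4(OCCO4)CC3=CC[C@H]2C)c1 | intermediate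
11 | β,γ-unsaturated hydroxy ketone: C3 ketone, C5=C6 alkene, 9β-CH(OH)Ar | COc1cc(C)c(O[Si](C(C)C)(C(C)C)C(C)C)c(C(O)[C@]2(C)[C@@H]3CCC(=O)CC3=CC[C@H]2C)c1 | intermediate (not isolated)
12 | conjugated hydroxy enone: C3 ketone, C4=C5 alkene, 9β-CH(OH)Ar | COc1cc(C)c(O[Si](C(C)C)(C(C)C)C(C)C)c(C(O)[C@]2(C)[C@@H]3CCC(=O)C=C3CC[C@H]2C)c1 | intermediate (not isolated)
13 | arylmethyl octalone: C3 ketone, C4=C5 alkene, 9β-CH2Ar, 9α-Me, 8α-Me, 10α-H | COc1cc(C)c(O[Si](C(C)C)(C(C)C)C(C)C)c(C[C@]2(C)[C@@H]3CCC(=O)C=C3CC[C@H]2C)c1 | intermediate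
14 | lithium enolate: C3–OLi, C3=C4 alkene, 5α-Me, cis-fused | COc1cc(C)c(O[Si](C(C)C)(C(C)C)C(C)C)c(C[C@]2(C)[C@@H]3CCC(O[Li])=C[C@]3(C)CC[C@H]2C)c1 | intermediate (not isolated)
15 | enol triflate: C3–OSO2CF3, C3=C4 alkene, 5α-Me, cis-fused | COc1cc(C)c(O[Si](C(C)C)(C(C)C)C(C)C)c(C[C@]2(C)[C@@H]3CCC(OS(=O)(=O)C(F)(F)F)=C[C@]3(C)CC[C@H]2C)c1 | intermediate
16 | isopropyl alkene: C3–CH(CH3)2, C3=C4 alkene, 5α-Me, cis-fused | COc1cc(C)c(O[Si](C(C)C)(C(C)C)C(C)C)c(C[C@]2(C)[C@@H]3CCC(C(C)C)=C[C@]3(C)CC[C@H]2C)c1 | intermediate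
17 | methyl prop-2-enoate (methyl acrylate) | C=CC(=O)OC | starting material
18 | methyl ester of the silyl-protected target: 4α-CH2CH2CO2Me, C3 isopropylidene, aryl O-TIPS | COc1cc(C)c(O[Si](C(C)C)(C(C)C)C(C)C)c(C[C@]2(C)[C@@H]3CCC(=C(C)C)[C@@H](CCC(=O)OC)[C@]3(C)CC[C@H]2C)c1 | intermediate
19 | methyl ester of the target (free phenol) | COc1cc(C)c(O)c(C[C@]2(C)[C@@H]3CCC(=C(C)C)[C@@H](CCC(=O)OC)[C@]3(C)CC[C@H]2C)c1 | intermediate (not isolated)
20 | 3-[(1S,4aS,5S,6R,8aR)-5-[(2-hydroxy-5-methoxy-3-methylphenyl)methyl]-5,6,8a-trimethyl-2-(propan-2-ylidene)decahydronaphthalen-1-yl]propanoic acid; decalin numbering (4S,5R,8R,9S,10S) | COc1cc(C)c(O)c(C[C@]2(C)[C@@H]3CCC(=C(C)C)[C@@H](CCC(=O)O)[C@]3(C)CC[C@H]2C)c1 | target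

## Step count and risk

Total step count: 10. Longest linear sequence: 8 steps (1, 2, 5, 6, 7, 8, 9, 10; the aryl branch 3, 4, 5–10 is equally long).

**Step 9 (proposed new ene reaction).** The alkene carbon C4 is neopentyl, and hydrogen transfer from the ring C2–H instead of the isopropyl C–H would give the endocyclic isomer; conversion may also be low. The fallback uses known chemistry only; it sets out from enone 13 and comes back at ester 18. Me2CuLi with Me3SiCl converts 13 into the trimethylsilyl enol ether F1 (5α-Me, cis-fused). A Tf2NH-catalysed Mukaiyama–Michael addition of F1 to methyl acrylate 17 gives the keto ester F2, with the acrylate entering C4 on the convex α face. Ramirez olefination (CBr4, PPh3, toluene, 80 °C) gives the dibromoalkene F3. Twofold Negishi methylation (Me2Zn, Pd(PtBu3)2, THF) then gives 18.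

**Step 2 (asymmetric Diels–Alder).** The α,β-disubstituted enal is a sluggish dienophile, the ketal may bind the catalyst, and the regio-, endo- and enantioselectivity are untested on this diene.

**Step 6 (hydrolysis and ionic deoxygenation).** The benzylic cation sits next to the quaternary C9 and carries only an ortho silyloxy donor, so a 1,2-shift or incomplete reduction is possible. The fallback sets out from carbinol 10 and comes back at octalone 13. Barton–McCombie deoxygenation is used: NaH, CS2, MeI give the xanthate F4; Bu3SnH, AIBN, toluene, 90 °C give the arylmethyl ketal F5. Hydrolysis and conjugation with 2 M HCl in THF then give 13.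

Further compounds
F1 | step 9 | trimethylsilyl enol ether: C3–OSiMe3, C3=C4 alkene, 5α-Me, cis-fused | COc1cc(C)c(O[Si](C(C)C)(C(C)C)C(C)C)c(C[C@]2(C)[C@@H]3CCC(O[Si](C)(C)C)=C[C@]3(C)CC[C@H]2C)c1
F2 | step 9 | keto ester: C3 ketone, 4α-CH2CH2CO2Me, 5α-Me | COc1cc(C)c(O[Si](C(C)C)(C(C)C)C(C)C)c(C[C@]2(C)[C@@H]3CCC(=O)[C@@H](CCC(=O)OC)[C@]3(C)CC[C@H]2C)c1
F3 | step 9 | dibromoalkene: C3=CBr2, 4α-CH2CH2CO2Me | COc1cc(C)c(O[Si](C(C)C)(C(C)C)C(C)C)c(C[C@]2(C)[C@@H]3CCC(=C(Br)Br)[C@@H](CCC(=O)OC)[C@]3(C)CC[C@H]2C)c1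
F4 | step 6 | S-methyl xanthate of carbinol 10 | COc1cc(C)c(O[Si](C(C)C)(C(C)C)C(C)C)c(C(OC(=S)SC)[C@]2(C)[C@@H]3CCC4(OCCO4)CC3=CC[C@H]2C)c1
F5 | step 6 | arylmethyl ketal: C3 ethylene ketal, C5=C6 alkene, 9β-CH2Ar | COc1cc(C)c(O[Si](C(C)C)(C(C)C)C(C)C)c(C[C@]2(C)[C@@H]3CCC4(OCCO4)CC3=CC[C@H]2C)c1
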